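## The problem

The target 11 is an open-chain diester. (S)-1-(3-Hydroxy-4,5-dimethoxyphenyl)propan-1-ol is acylated by a (Z)-2-(oxymethyl)but-2-enoic acid, and the primary oxygen of that acid carries an angeloyl [(Z)-2-methylbut-2-enoyl] group. There is no ring apart from the benzene ring, so the task is to build a branched four-carbon acid and to join three pieces through two ester oxygens, in an order that never asks for one ester to be cleaved beside the other. The only stereocentre is the benzylic carbinol carbon. No neighbouring group can direct it and it is too remote to influence either double bond, so it must come from a catalyst and the two alkene geometries must be set independently of it. Both trisubstituted alkenes hold the C3 methyl group cis to the ester carbonyl, the less stable arrangement; in the angelate this geometry can be bought, in the central enoate it has to be made kinetically and then kept. Little in the molecule survives rough treatment: the Z-enoates isomerise under base, nucleophilic catalysis or acyl activation, the CH2–O angelate is an allylic ester open to SN2′ attack and to ionisation by low-valent metals, the benzylic C–O bond on the alkoxy-rich arene is sensitive to acid and hydrogenolysis, and the phenol is free. The feature that opens the synthesis is the central enoate itself: C3 bears H and CH3, C2 bears the CH2O carbon and the carboxyl carbon C1, with H and CH2O on the same side. That is the pattern left when hydride and a one-carbon electrophile are added syn across C2≡C3 of a but-2-ynoate.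

## Retrosynthesis

**11 ⇒ 10 (O–Si).** The phenol is carried to the end as the tert-butyldimethylsilyl ether 10, because Et2Zn, the carbodiimide, i-Bu2AlH and the Mitsunobu betaine would all engage a free ArOH. A silyl ether is preferred to benzyl, allyl or acetal protection: its removal needs no hydrogen (benzylic ester), no palladium catalyst (allylic angelate) and no acid (benzylic C–O). The forward step must cleave only the Ar–O–Si bond, with buffered fluoride, in the presence of two esters.

**10 ⇒ 8 + 9 (CH2–O bond of the angelate).** The neighbouring cut, at the acyl–oxygen bond, would need an activated angeloyl species, and such species drift towards the tiglate. Cutting on the alkyl side lets angelic acid 9 act only as a carboxylate nucleophile. The precursor 8 is a primary allylic alcohol with one ester fewer. The forward Mitsunobu reaction must substitute at CH2 and not at C3, and must not expose the enoates to free phosphine.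

**8 ⇒ 5 + 6, through 7 (C2–CH2OH and C3–H).** This is the central disconnection. An olefination of acetaldehyde (cut at C2=C3) needs a purpose-built phosphonate and a second protecting group. A Morita–Baylis–Hillman adduct followed by allylic transposition delivers the thermodynamic isomer. Adding hydride and formaldehyde 6 across ynoate 5 forms the skeletal bond and the alkene geometry in one operation, and leaves the hydroxyl group free for the next step. The precursor 5 has no stereochemical element in its acyl part. The forward reaction has to deliver hydride 1,4 and not 1,2, trap allenolate 7 at C2 from the hydrogen side, and be worked up cold and neutral.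

**5 ⇒ 3 + 4 (acyl–oxygen bond of the benzylic ester).** Here the acyl cut is the safe one. But-2-ynoic acid 4 has no geometry to lose, and the C–O bond of alcohol 3, and with it the stereocentre, is not broken. The alkyl-side alternative, a Mitsunobu inversion, would activate an electron-rich benzylic carbon and invite racemisation. The forward reaction is a carbodiimide esterification.

**3 ⇒ 2 (benzylic C–CH2CH3 bond).** Catalytic enantioselective addition of Et2Zn to an aryl aldehyde creates exactly this 1-arylpropanol in one step with predictable facial sense. Asymmetric reduction of the corresponding propiophenone would cost two more steps and is kept in reserve. The forward step needs only a suitable amino alcohol ligand of the right hand.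

**2 ⇒ 1 (O–Si).** The commercial 3-hydroxy-4,5-dimethoxybenzaldehyde 1 already has the full substitution pattern of the arene; silylation is routine.

## Roads not taken

**Alternative 1:** The cut is the benzylic C–O bond. In the forward sense [Ir(cod)Cl]2 and a chiral phosphoramidite would ionise the cinnamyl carbonate A3 [methyl (E)-3-(3-silyloxy-4,5-dimethoxyphenyl)prop-2-enyl carbonate]. The caesium carboxylate of the complete diester acid A2 would then attack the aryl-bearing terminus to give the branched ester A1, creating the stereocentre and the ester bond together. The vinyl group of A1 would then be saturated and the phenol freed.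

- Merits: the route is convergent, the stereocentre is set late by a catalyst, and A2 is used only as a carboxylate, never acyl-activated.
- Weak points: A1 is both benzylic and allylic, so the same catalyst can re-ionise it, eroding the enantiomeric purity and leaking to the linear ester. A2 carries its own allylic ester, which low-valent iridium can also ionise. The terminal alkene must be reduced beside two enoates and a hydrogenolysis-prone C–O bond. A2 still has to be made with its Z-enoate, which calls for the same ynoate chemistry on a simple ester plus a non-hydrolytic ester cleavage.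
- Comparison: in convergence this road is better. The chosen plan sets against it a stereocentre fixed early on a simple aldehyde by a very dependable reaction, no late reduction, and no allyl-metal catalyst in the flask with the allylic angelate.

**Alternative 2:** The cut is the C2=C3 double bond. The sodium anion (NaH) of the diphenyl phosphonate A5 (the 2-(diphenoxyphosphoryl)-3-(triisopropylsilyloxy)propanoate of alcohol 3) would add to acetaldehyde A6 and lose diphenyl phosphate to give the Z-enoate A4.

- Merits: Z-selectivity of aryloxy phosphonates is a well-understood kinetic effect, and no aluminium hydride, (Me2N)3PO or gaseous formaldehyde is needed. In these respects it is the gentler key step.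
- Weak points: A5 must be built in several steps. Its anion carries a β-silyloxy group that can be expelled to give a phosphonoacrylate. A4 holds a primary alkyl silyl ether beside an aryl silyl ether, and fluoride would remove the aryl one first while acid endangers the benzylic ester.
- Comparison: the chosen plan is shorter, forms the C2–CH2OH bond and the geometry together, and delivers the free alcohol directly. It has to accept a more demanding reagent in return.

**Alternative 3:** The cut is the arene–benzylic carbon bond. NiBr2(dme), a chiral bis(oxazoline) and Mn powder would couple the aryl bromide A8 with the racemic 1-chloropropyl ester A9 of acid A2 to give A7, which is identical in structure with 10.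

- Merits: it is the most convergent route, and C–C bond and stereocentre arise in one enantioconvergent event with the whole acyl part in place.
- Weak points: the α-acyloxyalkyl radical and low-valent nickel meet two Michael acceptors and an allylic ester in the same molecule. A8 is electron-rich and slow in oxidative addition. A9 requires the acid chloride of A2, which means acyl activation next to a Z-enoate, and it is hydrolytically labile. A2 again needs the hydroalumination chemistry anyway.
- Comparison: the step count could be lower. The chosen plan sets against it that every step is an established reaction type on the functional-group class concerned and that no radical or low-valent metal ever meets the finished diester.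

Key step: step 4

## Route

Remarks on assumptions: formaldehyde 6 is used as the dry monomeric gas, generated immediately before use by cracking commercial paraformaldehyde and carried in with argon. Compounds 1, 4 and 9 are taken as purchased.

Step 1
Reactants: 1 3-hydroxy-4,5-dimethoxybenzaldehyde
Product: 2 3-(tert-butyldimethylsilyloxy)-4,5-dimethoxybenzaldehyde
Conditions: TBSCl, imidazole, DMF, 0 °C → rt
Reagents that add atoms: tert-butyldimethylsilyl chloride, CC(C)(C)[Si](C)(C)Cl
Why: Imidazole-promoted O-silylation of a phenol; the aldehyde is inert, and the aryl silyl ether removes the acidic O–H before the organozinc, carbodiimide, aluminium hydride and Mitsunobu steps.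

Step 2
Reactants: 2 3-(tert-butyldimethylsilyloxy)-4,5-dimethoxybenzaldehyde
Product: 3 (S)-1-[3-(tert-butyldimethylsilyloxy)-4,5-dimethoxyphenyl]propan-1-ol
Conditions: Et2Zn (2 equiv), (2S)-(−)-3-exo-(dimethylamino)isoborneol (5 mol %), toluene, 0 °C → rt; aq. NH4Cl
Reagents that add atoms: diethylzinc, CC[Zn]CC
Why: Amino alcohol-catalysed enantioselective addition of a dialkylzinc to an aryl aldehyde; the ethylzinc aminoalkoxide binds the aldehyde and a second Et2Zn in a bimetallic transition state, and the (2S)-ligand directs ethyl to the Si face of the carbonyl, which gives the S carbinol. Alkoxy-substituted benzaldehydes without ortho substituents are standard substrates and the uncatalysed addition is slow.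

Step 3
Reactants: 3 (S)-1-[3-(tert-butyldimethylsilyloxy)-4,5-dimethoxyphenyl]propan-1-ol; 4 but-2-ynoic acid
Product: 5 (S)-1-[3-(tert-butyldimethylsilyloxy)-4,5-dimethoxyphenyl]propyl but-2-ynoate
Conditions: DCC, DMAP (10 mol %), CH2Cl2, −20 → 0 °C
Reagents that add atoms: none
Why: Steglich esterification; the acid is activated and the carbinol C–O bond is never broken, so the stereocentre is retained, and low temperature with only catalytic DMAP limits conjugate addition of the pyridine to the ynoate.

Step 4
Reactants: 5 (S)-1-[3-(tert-butyldimethylsilyloxy)-4,5-dimethoxyphenyl]propyl but-2-ynoate; 6 formaldehyde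
Product: 8 (S)-1-[3-(tert-butyldimethylsilyloxy)-4,5-dimethoxyphenyl]propyl (Z)-2-(hydroxymethyl)but-2-enoate, via diisobutylaluminium allenolate 7 (not isolated)
Conditions: i-Bu2AlH (1.1 equiv), (Me2N)3PO (2–3 equiv), THF, 0 °C, 30 min; 5, 0 °C, 1 h; then CH2O (g, excess), −20 → 0 °C; cold aq. potassium sodium tartrate, pH 7
Reagents that add atoms: none
Why: The pre-formed complex of i-Bu2AlH with (Me2N)3PO is a soft, weakly Lewis acidic hydride donor that adds hydride to C3 of ynoate 5 in preference to the ester carbonyl and gives the aluminium allenolate 7 (an α-aluminated enoate). 7 then adds through C2 to formaldehyde in an aldol-type step that forms the C2–CH2O bond, and neutral hydrolysis releases 8. The closest known reaction type is conjugate hydroalumination of alk-2-ynoates with this reagent followed by aldehyde trapping, which gives (Z)-2-(hydroxyalkyl)alk-2-enoates. No ring closes and no stereocentre is formed; the benzylic centre is remote from the reacting atoms and is not touched. The first selectivity needed is 1,4- over 1,2-hydride delivery, secured by the phosphoramide ligand and by the contrast between the unhindered β-methyl ynoate terminus and the carbonyl of a hindered secondary ester. The second is alkene geometry: the H and CH3 on C3 of 7 lie in the plane in which the electrophile must reach C2, so formaldehyde enters past the hydrogen, the CH2OH carbon ends cis to H, and the methyl group ends cis to the ester. Holding the mixture at or below 0 °C and quenching cold at neutral pH prevents equilibration to the E isomer and hydride transfer from the aluminium alkoxide to excess formaldehyde.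

Step 5
Reactants: 8 (S)-1-[3-(tert-butyldimethylsilyloxy)-4,5-dimethoxyphenyl]propyl (Z)-2-(hydroxymethyl)but-2-enoate; 9 angelic acid [(Z)-2-methylbut-2-enoic acid]
Product: 10 (S)-1-[3-(tert-butyldimethylsilyloxy)-4,5-dimethoxyphenyl]propyl (Z)-2-{[(Z)-2-methylbut-2-enoyl]oxymethyl}but-2-enoate
Conditions: PPh3, diisopropyl azodicarboxylate (DIAD), THF, 0 °C, 15 min; then 9 and 8, 0 °C → rt
Reagents that add atoms: none
Why: Mitsunobu reaction; the primary allylic alcohol is activated as its alkoxyphosphonium ion and displaced at CH2 by the angelate anion, so the acid is never acyl-activated and keeps its Z geometry. Pre-forming the betaine keeps free phosphine away from the enoates, and direct attack at the unhindered CH2 should outrun attack at the methyl-bearing C3.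

Step 6
Reactants: 10 (S)-1-[3-(tert-butyldimethylsilyloxy)-4,5-dimethoxyphenyl]propyl (Z)-2-{[(Z)-2-methylbut-2-enoyl]oxymethyl}but-2-enoate
Product: 11 (S)-1-(3-hydroxy-4,5-dimethoxyphenyl)propyl (Z)-2-{[(Z)-2-methylbut-2-enoyl]oxymethyl}but-2-enoate (CNP0282120.1)
Conditions: Bu4NF, AcOH (1:1.2), THF, 0 °C
Reagents that add atoms: none
Why: Fluoride cleavage of an aryl silyl ether, driven by Si–F bond formation and fast for phenol ethers; the acetic acid buffer protonates the phenoxide as it forms, so the medium stays non-basic and the two esters and both Z-alkenes should persist.

## Compound list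

1 | 3-hydroxy-4,5-dimethoxybenzaldehyde | COc1cc(C=O)cc(O)c1OC | starting material
2 | 3-(tert-butyldimethylsilyloxy)-4,5-dimethoxybenzaldehyde | COc1cc(C=O)cc(O[Si](C)(C)C(C)(C)C)c1OC | intermediate
3 | (S)-1-[3-(tert-butyldimethylsilyloxy)-4,5-dimethoxyphenyl]propan-1-ol | O[C@@H](CC)c1cc(O[Si](C)(C)C(C)(C)C)c(OC)c(OC)c1 | intermediate
4 | but-2-ynoic acid | CC#CC(=O)O | starting material
5 | (S)-1-[3-(tert-butyldimethylsilyloxy)-4,5-dimethoxyphenyl]propyl but-2-ynoate | CC#CC(=O)O[C@@H](CC)c1cc(O[Si](C)(C)C(C)(C)C)c(OC)c(OC)c1 | intermediate
6 | formaldehyde | C=O | starting material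
7 | diisobutylaluminium allenolate of 5: 1-(diisobutylaluminiooxy)-1-{(S)-1-[3-(tert-butyldimethylsilyloxy)-4,5-dimethoxyphenyl]propoxy}buta-1,2-diene (allene axis not defined) | CC=C=C(O[Al](CC(C)C)CC(C)C)O[C@@H](CC)c1cc(O[Si](C)(C)C(C)(C)C)c(OC)c(OC)c1 | intermediate
8 | (S)-1-[3-(tert-butyldimethylsilyloxy)-4,5-dimethoxyphenyl]propyl (Z)-2-(hydroxymethyl)but-2-enoate | OC/C(=C/C)C(=O)O[C@@H](CC)c1cc(O[Si](C)(C)C(C)(C)C)c(OC)c(OC)c1 | intermediate
9 | angelic acid, (Z)-2-methylbut-2-enoic acid | C/C=C(/C)C(=O)O | starting material
10 | (S)-1-[3-(tert-butyldimethylsilyloxy)-4,5-dimethoxyphenyl]propyl (Z)-2-{[(Z)-2-methylbut-2-enoyl]oxymethyl}but-2-enoate | C/C=C(/C)C(=O)OC/C(=C/C)C(=O)O[C@@H](CC)c1cc(O[Si](C)(C)C(C)(C)C)c(OC)c(OC)c1 | intermediate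
11 | (S)-1-(3-hydroxy-4,5-dimethoxyphenyl)propyl (Z)-2-{[(Z)-2-methylbut-2-enoyl]oxymethyl}but-2-enoate | C/C=C(/C)C(=O)OC/C(=C/C)C(=O)O[C@@H](CC)c1cc(O)c(OC)c(OC)c1 | target

## Step count and least certain steps

Total steps: 6. Longest linear sequence: 6 steps (1 → 11); 4, 6 and 9 enter as purchased materials.

**Step 4 (key step).** Three processes threaten it:

- hydride delivery to the ester carbonyl instead of C3, if complexation of the aluminium hydride by the phosphoramide is incomplete, which would cleave the benzylic ester;
- loss of geometric control, if allenolate 7 is trapped slowly, for instance because formaldehyde repolymerises in the inlet, or if the product equilibrates during a warm or basic work-up;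
- hydride transfer from the product aluminium alkoxide to excess formaldehyde.

Fallback, setting out from 5: syn-hydrostannation with Bu3SnH under Pd(PPh3)4 (zerovalent palladium) places tin on C2 and hydrogen on C3 from the same side, to give (S)-1-[3-(tert-butyldimethylsilyloxy)-4,5-dimethoxyphenyl]propyl (E)-2-(tributylstannyl)but-2-enoate F1. Iododestannylation with I2 in CH2Cl2 at 0 °C, with retention, gives (S)-1-[3-(tert-butyldimethylsilyloxy)-4,5-dimethoxyphenyl]propyl (E)-2-iodobut-2-enoate F2. A Stille coupling of F2 with (tributylstannyl)methanol (Pd(PPh3)4, CuI) installs the CH2OH group with retention and rejoins the route at 8. No hydride reagent meets the ester in this sequence.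

**Step 5.** The likely failure is attack of the carboxylate at C3 of the activated alcohol (the SN2′ course), which transposes the double bond; phosphine-induced isomerisation of a Z-enoate is a lesser risk. Fallback, from 8 and 9: 9 is converted with 2,4,6-trichlorobenzoyl chloride and Et3N in toluene into (Z)-2-methylbut-2-enoic 2,4,6-trichlorobenzoic anhydride F3. F3 acylates the oxygen of 8 and rejoins the route at 10. Substitution at the allylic carbon is then excluded. The price is the known tendency of activated angelates to isomerise, which is limited by low temperature and by leaving out nucleophilic catalysts.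

**Step 6.** The risk is that fluoride or the phenoxide it releases acts as a base or nucleophile towards the diester, causing ester exchange or Z-to-E drift, since the finished molecule is the most fragile compound of the route. Fallback, from 8: buffered fluoride desilylation at this earlier stage gives (S)-1-(3-hydroxy-4,5-dimethoxyphenyl)propyl (Z)-2-(hydroxymethyl)but-2-enoate F4. A Mitsunobu reaction of F4 with 9 then gives 11 directly. The carboxylic acid is several pKa units more acidic than the phenol and so serves as the pronucleophile, and the phenol cannot be activated as the alcohol partner.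

**Step 2.** The risk is erosion of enantioselectivity through uncatalysed or zinc alkoxide-mediated background addition to this alkoxy-rich aldehyde. Fallback, from 2: EtMgBr gives racemic 1-[3-(tert-butyldimethylsilyloxy)-4,5-dimethoxyphenyl]propan-1-ol F5, and MnO2 oxidation gives 1-[3-(tert-butyldimethylsilyloxy)-4,5-dimethoxyphenyl]propan-1-one F6. Borane reduction of F6 with BH3·SMe2 and catalytic (R)-2-methyl-CBS-oxazaborolidine, which gives the S alcohol when the aryl group is the larger substituent, rejoins the route at 3.

## Further compounds

F1 | step 4 | (S)-1-[3-(tert-butyldimethylsilyloxy)-4,5-dimethoxyphenyl]propyl (E)-2-(tributylstannyl)but-2-enoate | C/C=C(/[Sn](CCCC)(CCCC)CCCC)C(=O)O[C@@H](CC)c1cc(O[Si](C)(C)C(C)(C)C)c(OC)c(OC)c1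
F2 | step 4 | (S)-1-[3-(tert-butyldimethylsilyloxy)-4,5-dimethoxyphenyl]propyl (E)-2-iodobut-2-enoate | C/C=C(/I)C(=O)O[C@@H](CC)c1cc(O[Si](C)(C)C(C)(C)C)c(OC)c(OC)c1
F3 | step 5 | (Z)-2-methylbut-2-enoic 2,4,6-trichlorobenzoic anhydride | C/C=C(/C)C(=O)OC(=O)c1c(Cl)cc(Cl)cc1Cl
F4 | step 6 | (S)-1-(3-hydroxy-4,5-dimethoxyphenyl)propyl (Z)-2-(hydroxymethyl)but-2-enoate | OC/C(=C/C)C(=O)O[C@@H](CC)c1cc(O)c(OC)c(OC)c1
F5 | step 2 | rac-1-[3-(tert-butyldimethylsilyloxy)-4,5-dimethoxyphenyl]propan-1-ol | CCC(O)c1cc(O[Si](C)(C)C(C)(C)C)c(OC)c(OC)c1
F6 | step 2 | 1-[3-(tert-butyldimethylsilyloxy)-4,5-dimethoxyphenyl]propan-1-one | CCC(=O)c1cc(O[Si](C)(C)C(C)(C)C)c(OC)c(OC)c1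
A1 | alternative 1 | (S)-1-[3-(tert-butyldimethylsilyloxy)-4,5-dimethoxyphenyl]prop-2-enyl (Z)-2-{[(Z)-2-methylbut-2-enoyl]oxymethyl}but-2-enoate | C/C=C(/C)C(=O)OC/C(=C/C)C(=O)O[C@@H](C=C)c1cc(O[Si](C)(C)C(C)(C)C)c(OC)c(OC)c1
A2 | alternative 1 | (Z)-2-{[(Z)-2-methylbut-2-enoyl]oxymethyl}but-2-enoic acid | C/C=C(/C)C(=O)OC/C(=C/C)C(=O)O
A3 | alternative 1 | methyl (E)-3-[3-(tert-butyldimethylsilyloxy)-4,5-dimethoxyphenyl]prop-2-enyl carbonate | COC(=O)OC/C=C/c1cc(O[Si](C)(C)C(C)(C)C)c(OC)c(OC)c1
A4 | alternative 2 | (S)-1-[3-(tert-butyldimethylsilyloxy)-4,5-dimethoxyphenyl]propyl (Z)-2-(triisopropylsilyloxymethyl)but-2-enoate | C/C=C(/CO[Si](C(C)C)(C(C)C)C(C)C)C(=O)O[C@@H](CC)c1cc(O[Si](C)(C)C(C)(C)C)c(OC)c(OC)c1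
A5 | alternative 2 | (S)-1-[3-(tert-butyldimethylsilyloxy)-4,5-dimethoxyphenyl]propyl 2-(diphenoxyphosphoryl)-3-(triisopropylsilyloxy)propanoate (both epimers at C2) | CC(C)[Si](C(C)C)(C(C)C)OCC(C(=O)O[C@@H](CC)c1cc(O[Si](C)(C)C(C)(C)C)c(OC)c(OC)c1)P(=O)(Oc1ccccc1)Oc1ccccc1
A6 | alternative 2 | acetaldehyde | CC=O
A7 | alternative 3 | (S)-1-[3-(tert-butyldimethylsilyloxy)-4,5-dimethoxyphenyl]propyl (Z)-2-{[(Z)-2-methylbut-2-enoyl]oxymethyl}but-2-enoate (same structure as 10) | C/C=C(/C)C(=O)OC/C(=C/C)C(=O)O[C@@H](CC)c1cc(O[Si](C)(C)C(C)(C)C)c(OC)c(OC)c1
A8 | alternative 3 | (5-bromo-2,3-dimethoxyphenoxy)(tert-butyl)dimethylsilane | COc1cc(Br)cc(O[Si](C)(C)C(C)(C)C)c1OC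
A9 | alternative 3 | rac-1-chloropropyl (Z)-2-{[(Z)-2-methylbut-2-enoyl]oxymethyl}but-2-enoate | C/C=C(/C)C(=O)OC/C(=C/C)C(=O)OC(Cl)CC
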